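Retrosynthetic overview
- **Feature.** The core is an 11-oxabicyclo[4.4.1]undecane: two seven-membered rings that share the ether O, C5 and C10. Ring A (O, C10, C1, C2, C3, C4, C5, the oxepinone) has the atom sequence of a 6-methyl-2,3-dihydropyran-4-one (O, C10, C2, C3, C4, C5) with one extra carbon, C1, slipped into its C10–C2 bond. The tetrasubstituted C10 is tied back to C5 through ring B (O, C5, C6, C7, C8, C9, C10).
- **Late disconnections.** C4=C15 and C11=C13 go back to dimethylaminomethyl groups, unmasked last. The C8 angelate goes back to the epimeric C8 alcohol (inversion), then to a C8 ketone and a C8 methylene. The C1=C2 enone goes back to a C2=C3 enol silane.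
- **Key disconnection.** C9–C10 is cut and C2–C10 is re-joined. Rings A and B become a cyclopropane-fused pyranone (donor O on C10, acceptor C3=O on C2) whose C5 side chain carries an allylsilane on C7.
- **Early disconnections.** C1 comes from the pyranone enol ether (directed Simmons–Smith). The pyranone comes from a C5 aldehyde and a 1-methoxy-3-siloxydiene (C4–C5 and O–C10). C7–C8 comes from anti conjugate addition to an (S)-butenolide that supplies C6.
- **Order of ring formation.** Lactone (chiral pool), pyranone, cyclopropane, then rings A and B together in one cascade.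

Key step: step 9

Numbering: C1–C10 as above; C11, C12, C13 are the lactone α-carbon, carbonyl and methylene; C14 is the methyl on C10; C15 is the methylene on C4. The C7 substituent is bonded through its central alkene carbon C8 (3-(trimethylsilyl)prop-1-en-2-yl), which is what makes ring B seven-membered.

Assumption: the trans-lactone is taken to lock ring B as a chair whose concave face lies over ring A, so reagents reach C8 only from the convex face; hydride reduction should then give the 8-epi alcohol, and the ester has to be introduced with inversion.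

Step 1
Reactants: 1 (S)-5-(hydroxymethyl)furan-2(5H)-one
Product: 2 (S)-5-[(trimethylsilyloxy)methyl]furan-2(5H)-one
Conditions: Me3SiCl, imidazole, CH2Cl2, 0 °C; filtration, concentration
Reagents that add atoms: chlorotrimethylsilane, C[Si](C)(C)Cl
Why: Routine imidazole-mediated O-silylation; the labile trimethylsilyl ether only has to mask the hydroxyl during the organometallic step and falls off in its work-up, so no acid-demanding deprotection is needed once the allylsilane is in place.

Step 2
Reactants: 2 (S)-5-[(trimethylsilyloxy)methyl]furan-2(5H)-one; 3 2-bromoallyltrimethylsilane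
Product: 6 (4R,5S)-5-(hydroxymethyl)-4-[3-(trimethylsilyl)prop-1-en-2-yl]dihydrofuran-2(3H)-one (trans; 6S,7R), via vinyl Grignard reagent 4 (not isolated), via bis-silyl ketene acetal 5 (not isolated)
Conditions: 3, Mg, THF, reflux; CuBr·SMe2 (20 mol %), Me3SiCl, 2, THF, −78 °C; 1 M aq citric acid, 0 °C
Reagents that add atoms: none
Why: Copper-catalysed, Me3SiCl-accelerated conjugate addition of a vinyl Grignard reagent to a butenolide: the C6 substituent shields its own face, C7–C8 forms anti to it and sets 7R (trans-lactone), and the brief citric acid work-up cleaves only the two O–Si bonds, since a C-allylsilane tolerates dilute aqueous acid.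

Step 3
Reactants: 6 (4R,5S)-5-(hydroxymethyl)-4-[3-(trimethylsilyl)prop-1-en-2-yl]dihydrofuran-2(3H)-one
Product: 7 (2S,3R)-5-oxo-3-[3-(trimethylsilyl)prop-1-en-2-yl]tetrahydrofuran-2-carbaldehyde (C5 aldehyde)
Conditions: Dess–Martin periodinane, NaHCO3, CH2Cl2, 0 °C
Reagents that add atoms: none
Why: Dess–Martin oxidation under buffered, non-basic conditions stops at the aldehyde and should not epimerise C6, whose trans arrangement is in any case the more stable one.

Step 4
Reactants: 8 (E)-4-methoxypent-3-en-2-one
Product: 9 (E)-4-methoxy-2-(trimethylsilyloxy)penta-1,3-diene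
Conditions: Me3SiOTf, Et3N, Et2O, 0 °C
Reagents that add atoms: trimethylsilyl triflate, C[Si](C)(C)OS(=O)(=O)C(F)(F)F
Why: Soft enolisation of the methyl ketone silylates on the CH3 side and leaves the E enol ether untouched, which gives the 1-methoxy-3-siloxydiene that carries the future C14 methyl on its oxygenated terminus.

Step 5
Reactants: 7 C5 aldehyde; 9 (E)-4-methoxy-2-(trimethylsilyloxy)penta-1,3-diene
Product: 11 (4R,5S)-5-[(2S)-6-methyl-4-oxo-3,4-dihydro-2H-pyran-2-yl]-4-[3-(trimethylsilyl)prop-1-en-2-yl]dihydrofuran-2(3H)-one (5S,6S,7R; 5,6-syn), via silylated aldol adduct 10 (not isolated)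
Conditions: (S)-BINOL (20 mol %), Ti(OiPr)4 (10 mol %), 4 Å MS, Et2O, −20 °C; pyridinium p-toluenesulfonate (10 mol %), CH2Cl2/MeOH, 0 °C
Reagents that add atoms: none
Why: Formal hetero-Diels–Alder reaction by the Mukaiyama aldol/cyclisation pathway under BINOL–titanium catalysis: the acyl-bound lactone oxygen is too weak a donor to form a chelate and the Felkin–Anh/Cornforth preference of the aldehyde points to the unwanted 5,6-anti isomer, so the (S)-BINOL complex, which directs silyl nucleophiles to the Si face of aldehydes, is relied on to set 5S, and mild acid then closes O–C10 by addition–elimination with loss of the methoxy group.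

Step 6
Reactants: 11 dihydropyranone (5S,6S,7R)
Product: 12 allylic alcohol, (2S,4S)-4-hydroxy-6-methyl-3,4-dihydro-2H-pyran-2-yl lactone (3S; 3-OH cis to the C5 side chain)
Conditions: NaBH4, CeCl3·7H2O, MeOH, −78 °C; aq NaHCO3
Reagents that add atoms: none
Why: Luche 1,2-reduction: hydride adds axially to the half-chair that holds C6 equatorial and gives the pseudo-equatorial 3S alcohol cis to the C5 side chain, while lactone and allylsilane are inert.

Step 7
Reactants: 12 allylic alcohol (3S)
Product: 13 cyclopropyl carbinol, 5-hydroxy-1-methyl-2-oxabicyclo[4.1.0]heptan-3-yl lactone (C1, 3-OH and C6 all on one face of the pyran; C14 on the other)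
Conditions: Et2Zn, CH2I2, CH2Cl2, −20 → 0 °C
Reagents that add atoms: diiodomethane, ICI
Why: Hydroxyl-directed Furukawa-modified Simmons–Smith cyclopropanation, as practised on glycals: the zinc carbenoid held by the C3 oxygen is delivered to the electron-rich C2=C10 enol ether on the face of the OH group, which is also the face of C6, so C1 ends up syn and the C14 methyl anti to the tether, and direction plus enol-ether activation should outpace attack on the allylsilane alkene; a basic sulfur ylide on the enone is avoided because it would threaten E1cB opening at C4–C5 and attack on the lactone.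

Step 8
Reactants: 13 cyclopropyl carbinol
Product: 14 donor–acceptor cyclopropane, 1-methyl-5-oxo-2-oxabicyclo[4.1.0]heptan-3-yl lactone with the allylsilane on C7 (2R,5S,6S,7R,10S; C1 syn to C6)
Conditions: Pr4N[RuO4] (5 mol %), N-methylmorpholine N-oxide, 4 Å MS, CH2Cl2, 23 °C
Reagents that add atoms: none
Why: Ley–Griffith oxidation is neutral and therefore suited to the acid-sensitive 2-alkoxycyclopropyl carbinol; it restores the acceptor at C3 and completes the donor–acceptor cyclopropane without touching any stereocentre.

Step 9
Reactants: 14 donor–acceptor cyclopropane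
Product: 16 11-oxabicyclo[4.4.1]undecene with C2=C3 trimethylsilyl enol ether, C8 exocyclic methylene and trans-fused lactone (C9 on C10 cis to C6 on C5; 10R by CIP, same spatial arrangement as in the target), via oxocarbenium enol silane triflate 15 (not isolated)
Conditions: Me3SiOTf (20 mol %), 2,6-di-tert-butyl-4-methylpyridine (30 mol %), CH2Cl2 (0.005 M), −78 → −30 °C; Et3N quench
Reagents that add atoms: none
Why: Proposed new method: Me3SiOTf silylates the C3 ketone oxygen, the C2–C10 bond (flanked by the ring oxygen on C10 and the carbonyl on C2) breaks heterolytically to the seven-membered oxocarbenium ion/C2=C3 enol silane 15, the CH2= terminus (C9) of the allylsilane adds to C10, and loss of the β-silyl group leaves the C8 methylene and returns Me3SiOTf, so the step is an isomerisation catalytic in silicon. The closest known reaction types are the Me3SiOTf-induced ring expansion of cyclopropane-fused pyranones and cyclopropanated glycals to oxepanes with external allylsilanes, and intramolecular Sakurai/Prins closures of oxepanes from acyclic oxocarbenium ions; their merger in a bridging sense is what is new. Ring A (O, C10, C1, C2, C3, C4, C5) arises without a new bond, by expansion of the pyran through scission of the ring-fusion bond, whereas ring B (O, C5, C6, C7, C8, C9, C10) closes 7-endo-trig at the C10=O+ bond, which lies inside the new ring, and endo with respect to the C8=C9 alkene. The only new stereocentre, C10, is fixed by the tether: C9 hangs from C5 through C6–C7–C8 and reaches only the face of C10 syn to C6, the trans-lactone keeps C6–O and C7–C11 pseudo-equatorial on a chair-like ring B, and in 14 the C14 methyl already points to the opposite face, so even an opening with SN2 character leads to the same isomer. The step needs C–C capture to outrun proton loss from C1 or C14, protodesilylation and intermolecular reaction, which is served by the hindered pyridine (it scavenges TfOH only), low temperature, high dilution and the high nucleophilicity of a 2-substituted allylsilane, while the lactone carbonyl is a much poorer silyl acceptor than the cyclopropyl ketone and re-closure to 14 costs nothing.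

Step 10
Reactants: 16 bicyclic enol silane
Product: 17 C1=C2 enone (C3 ketone) with C8 methylene, configuration at C5, C6, C7, C10 as in the target
Conditions: Pd(OAc)2 (1.1 equiv), MeCN, 23 °C
Reagents that add atoms: none
Why: Saegusa–Ito oxidation: palladation of the regiodefined C2=C3 enol silane at C2 and β-hydride loss from C1, the only position that offers one, gives the C1=C2 enone, and the unactivated C8 methylene should not interfere.

Step 11
Reactants: 17 enone with C8 methylene
Product: 19 C3-enone C8-ketone, via spiro ozonide 18 (not isolated)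
Conditions: O3, CH2Cl2, −78 °C (Sudan Red 7B end point); Me2S, −78 → 23 °C
Reagents that add atoms: ozone, [O-][O+]=O
Why: Ozonolysis with reductive work-up: the electron-rich 1,1-disubstituted C8 methylene reacts far faster than the electron-poor, neopentyl C1=C2 enone, and a dye end point prevents over-oxidation.

Step 12
Reactants: 19 C3-enone C8-ketone
Product: 20 8-epi alcohol (8S; OH on the concave face, H8 on the convex face)
Conditions: NaBH4, CH2Cl2/MeOH (1:1), −78 °C; AcOH quench at −78 °C
Reagents that add atoms: none
Why: Chemoselective borohydride reduction at low temperature in CH2Cl2/MeOH, conditions under which a saturated ketone (here further activated by its β-oxygen substituents) is reduced before a conjugated enone; the concave face of C8 lies over ring A, so hydride should arrive from the convex face and give the 8S alcohol.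

Step 13
Reactants: 20 8-epi alcohol
Product: 21 C8 triethylsilyl ether of 20
Conditions: Et3SiOTf, 2,6-lutidine, CH2Cl2, −78 → −20 °C
Reagents that add atoms: triethylsilyl triflate, CC[Si](CC)(CC)OS(=O)(=O)C(F)(F)F
Why: Silyl triflate/lutidine silylation copes with the hindered concave hydroxyl and masks it before strong base is used, which also rules out its transannular addition to C1.

Step 14
Reactants: 21 C8 triethylsilyl ether
Product: 23 bis-Mannich base, CH2NMe2 on C4 and on C11 (both new centres immaterial), via dilithium bis-enolate 22 (not isolated)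
Conditions: LiN(iPr)2 (2.4 equiv), THF, −78 °C; Me2N=CH2 I (5 equiv), −78 → 0 °C
Reagents that add atoms: Eschenmoser's salt (dimethylmethyleneammonium iodide), C=[N+](C)C.[I-]
Why: Double Mannich reaction of pre-formed lithium enolates with Eschenmoser's salt: the enone can only enolise toward C4 (C10 bears no hydrogen) and the lactone toward C11, the C5–O bond lies close to the nodal plane of the C3=C4 enolate so β-elimination is disfavoured, and the two new centres are of no consequence because both become sp2 in step 17.

Step 15
Reactants: 23 bis-Mannich base silyl ether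
Product: 24 bis-Mannich base with free 8S alcohol
Conditions: HF·pyridine, pyridine, THF, 0 °C; aq NaHCO3
Reagents that add atoms: none
Why: Fluoride-mediated cleavage of the triethylsilyl ether; the amines are merely protonated and the masked methylene groups stay in place.

Step 16
Reactants: 24 bis-Mannich base alcohol; 25 angelic acid, (Z)-2-methylbut-2-enoic acid
Product: 26 8R angelate bis-Mannich base
Conditions: PPh3, diisopropyl azodicarboxylate (DIAD), toluene, 0 → 23 °C
Reagents that add atoms: none
Why: Mitsunobu esterification: SN2 displacement of the activated concave C8–O bond by angelate from the open convex face inverts C8 to 8R, the acid is never activated at its carbonyl group so the Z alkene should be kept, and with both Michael acceptors still masked as amines (C13 trans to C8 on the lactone, out of reach of the backside of C8) neither phosphine nor hydrazide finds an electrophile.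

Step 17
Reactants: 26 8R angelate bis-Mannich base
Product: 28 CNP0335602.1 (5S,6S,7R,8R,10S), via bis(trimethylammonium) diiodide 27 (not isolated)
Conditions: MeI, THF, 23 °C; aq NaHCO3, CH2Cl2, 23 °C
Reagents that add atoms: none
Why: Exhaustive N-methylation followed by mild-base β-elimination of trimethylamine (Hofmann-type, E1cB) is the classical unmasking of α-methylene carbonyl groups from Mannich bases and releases C4=C15 and C11=C13 last, under conditions that leave the angelate and all stereocentres untouched.

Compound list
1 | (S)-5-(hydroxymethyl)furan-2(5H)-one | O=C1O[C@H](CO)C=C1 | starting material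
2 | (S)-5-[(trimethylsilyloxy)methyl]furan-2(5H)-one | O=C1O[C@H](CO[Si](C)(C)C)C=C1 | intermediate
3 | 2-bromoallyltrimethylsilane | C=C(Br)C[Si](C)(C)C | starting material
4 | [3-(trimethylsilyl)prop-1-en-2-yl]magnesium bromide | C=C([Mg]Br)C[Si](C)(C)C | intermediate
5 | bis-silyl ketene acetal of 6 | C1=C(O[Si](C)(C)C)O[C@H](CO[Si](C)(C)C)[C@H]1C(=C)C[Si](C)(C)C | intermediate
6 | trans hydroxymethyl lactone (6S,7R) | C1C(=O)O[C@H](CO)[C@H]1C(=C)C[Si](C)(C)C | intermediate
7 | C5 aldehyde | C1C(=O)O[C@H](C=O)[C@H]1C(=C)C[Si](C)(C)C | intermediate
8 | (E)-4-methoxypent-3-en-2-one | CO/C(C)=C/C(C)=O | starting material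
9 | (E)-4-methoxy-2-(trimethylsilyloxy)penta-1,3-diene | CO/C(C)=C/C(=C)O[Si](C)(C)C | intermediate
10 | (5S) Mukaiyama aldol adduct, C5 trimethylsilyl ether | C1C(=O)O[C@H]([C@@H](O[Si](C)(C)C)CC(=O)/C=C(\C)OC)[C@H]1C(=C)C[Si](C)(C)C | intermediate
11 | 6-methyldihydropyran-4-one (5S,6S,7R) | C1C(=O)O[C@H]([C@@H]3CC(=O)C=C(C)O3)[C@H]1C(=C)C[Si](C)(C)C | intermediate
12 | (3S) allylic alcohol | C1C(=O)O[C@H]([C@@H]3C[C@H](O)C=C(C)O3)[C@H]1C(=C)C[Si](C)(C)C | intermediate
13 | cyclopropyl carbinol (C1 syn to 3-OH and C6) | C1C(=O)O[C@H]([C@@H]3C[C@H](O)[C@@H]4C[C@]4(C)O3)[C@H]1C(=C)C[Si](C)(C)C | intermediate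
14 | donor–acceptor cyclopropyl ketone, key precursor | C1C(=O)O[C@H]([C@@H]3CC(=O)[C@@H]4C[C@]4(C)O3)[C@H]1C(=C)C[Si](C)(C)C | intermediate
15 | seven-membered oxocarbenium ion/C3 enol silane, triflate | C1C(=O)O[C@H]([C@@H]3CC(O[Si](C)(C)C)=CCC(C)=[O+]3)[C@H]1C(=C)C[Si](C)(C)C.[O-]S(=O)(=O)C(F)(F)F | intermediate
16 | bicyclic C2=C3 enol silane with C8 methylene, key product | C1C(=O)O[C@H]2[C@H]1C(=C)C[C@@]1(C)CC=C(O[Si](C)(C)C)C[C@@H]2O1 | intermediate
17 | C1=C2 enone with C8 methylene | C1C(=O)O[C@H]2[C@H]1C(=C)C[C@@]1(C)C=CC(=O)C[C@@H]2O1 | intermediate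
18 | spiro ozonide at C8 | C1C(=O)O[C@H]2[C@H]1C3(OCOO3)C[C@@]1(C)C=CC(=O)C[C@@H]2O1 | intermediate
19 | C3-enone C8-ketone | C1C(=O)O[C@H]2[C@H]1C(=O)C[C@@]1(C)C=CC(=O)C[C@@H]2O1 | intermediate
20 | 8-epi (8S) alcohol | C1C(=O)O[C@H]2[C@H]1[C@@H](O)C[C@@]1(C)C=CC(=O)C[C@@H]2O1 | intermediate
21 | C8 triethylsilyl ether | C1C(=O)O[C@H]2[C@H]1[C@@H](O[Si](CC)(CC)CC)C[C@@]1(C)C=CC(=O)C[C@@H]2O1 | intermediate
22 | dilithium bis-enolate (C3=C4 and C11=C12) | C1=C(O[Li])O[C@H]2[C@H]1[C@@H](O[Si](CC)(CC)CC)C[C@@]1(C)C=CC(O[Li])=C[C@@H]2O1 | intermediate
23 | bis-Mannich base silyl ether | CN(C)CC1C(=O)O[C@H]2[C@H]1[C@@H](O[Si](CC)(CC)CC)C[C@@]1(C)C=CC(=O)C(CN(C)C)[C@@H]2O1 | intermediate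
24 | bis-Mannich base 8S alcohol | CN(C)CC1C(=O)O[C@H]2[C@H]1[C@@H](O)C[C@@]1(C)C=CC(=O)C(CN(C)C)[C@@H]2O1 | intermediate
25 | angelic acid | C/C=C(/C)C(=O)O | starting material
26 | 8R angelate bis-Mannich base | CN(C)CC1C(=O)O[C@H]2[C@H]1[C@H](OC(=O)/C(C)=C\C)C[C@@]1(C)C=CC(=O)C(CN(C)C)[C@@H]2O1 | intermediate
27 | bis(trimethylammonium) diiodide | C[N+](C)(C)CC1C(=O)O[C@H]2[C@H]1[C@H](OC(=O)/C(C)=C\C)C[C@@]1(C)C=CC(=O)C(C[N+](C)(C)C)[C@@H]2O1.[I-].[I-] | intermediate
28 | CNP0335602.1 | C=C1C(=O)O[C@H]2[C@H]1[C@H](OC(=O)/C(C)=C\C)C[C@@]1(C)C=CC(=O)C(=C)[C@@H]2O1 | target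

Total step count: 17. Longest linear sequence: 16 (steps 1–3 and 5–17; step 4 is the side branch).

Steps most likely to fail

**1. Step 9 (new method).** Proton loss from C1 or C14 of the oxocarbenium ion, protodesilylation of the allylsilane or unproductive re-closure may outrun the bridging C–C bond formation.
The fallback uses known reaction types only; the two events are separated and their order is reversed. It sets out from 11 and returns at 17.
- Me3SiOTf (or TiCl4) promotes an intramolecular Hosomi–Sakurai conjugate addition of the allylsilane to C10 of the vinylogous ester. This should give the bridged 10-oxabicyclo[4.3.1]decene enol silane F1, with C9–C10 in place and the enol silane regiodefined.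
- Furukawa cyclopropanation of that enol silane gives the siloxycyclopropane F2.
- FeCl3 in DMF cleaves its ring-fusion bond (one-carbon ring expansion of siloxycyclopropanes) to the β-chloro ketone F3.
- NaOAc in MeOH eliminates HCl to give enone 17. The inserted carbon becomes C2 and the old pyranone carbon next to C10 becomes C1. Steps 6–10 are skipped.

**2. Step 5.** Facial selectivity may erode because catalyst control has to work against the Felkin–Anh/Cornforth bias of the aldehyde.
In the fallback the lactone carbonyl is taken out of play, so that the ring oxygen becomes a true ether donor and substrate control works in the right direction. It sets out from 6 and returns at 11.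
- 6 is silylated (Et3SiCl, imidazole) to the triethylsilyl ether F4.
- Reduction (iBu2AlH, toluene, −78 °C) gives the lactol F5.
- Capping (tBuMe2SiCl, imidazole) gives the anomeric silyl acetal F6.
- Swern oxidation, which converts primary triethylsilyl ethers directly, gives the aldehyde F7.
- MgBr2·OEt2 chelates the aldehyde and ring oxygens. Cyclocondensation with 9 from the face opposite C7, then pyridinium p-toluenesulfonate, gives the 5,6-syn dihydropyranone F8.
- Et3N·3HF frees the lactol F9, and Pr4N[RuO4]/N-methylmorpholine N-oxide oxidises it to 11.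

**3. Step 16.** Activation of the concave hydroxyl by the bulky phosphonium reagent may be slow. This would leave room for E2 elimination toward C9 or for transannular addition of the hydroxyl to C1.
In the fallback, activation and displacement are separated. It sets out from 24 and returns at 26.
- ClCH2SO2Cl/pyridine, a much smaller electrophile, converts 24 to the chloromethanesulfonate F10.
- F10 is displaced by caesium angelate F11 (from 25 and Cs2CO3) with 18-crown-6 in toluene. This is an SN2 inversion by a poorly basic, naked carboxylate and gives 26.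

Further compounds
F1 | step 9 | bridged 10-oxabicyclo[4.3.1]decene enol silane | C1C(=O)O[C@H]2[C@H]1C(=C)C[C@@]1(C)C=C(O[Si](C)(C)C)C[C@@H]2O1
F2 | step 9 | siloxycyclopropane (cyclopropane face immaterial) | C1C(=O)O[C@H]2[C@H]1C(=C)C[C@@]1(C)C3CC3(O[Si](C)(C)C)C[C@@H]2O1
F3 | step 9 | ring-expanded β-chloro ketone | C1C(=O)O[C@H]2[C@H]1C(=C)C[C@@]1(C)C(Cl)CC(=O)C[C@@H]2O1
F4 | step 5 | triethylsilyl ether of 6 | C1C(=O)O[C@H](CO[Si](CC)(CC)CC)[C@H]1C(=C)C[Si](C)(C)C
F5 | step 5 | lactol (anomers) | C1C(O)O[C@H](CO[Si](CC)(CC)CC)[C@H]1C(=C)C[Si](C)(C)C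
F6 | step 5 | anomeric tert-butyldimethylsilyl acetal | C1C(O[Si](C)(C)C(C)(C)C)O[C@H](CO[Si](CC)(CC)CC)[C@H]1C(=C)C[Si](C)(C)C
F7 | step 5 | tetrahydrofuran aldehyde | C1C(O[Si](C)(C)C(C)(C)C)O[C@H](C=O)[C@H]1C(=C)C[Si](C)(C)C
F8 | step 5 | 5,6-syn dihydropyranone silyl acetal | C1C(O[Si](C)(C)C(C)(C)C)O[C@H]([C@@H]3CC(=O)C=C(C)O3)[C@H]1C(=C)C[Si](C)(C)C
F9 | step 5 | dihydropyranone lactol | C1C(O)O[C@H]([C@@H]3CC(=O)C=C(C)O3)[C@H]1C(=C)C[Si](C)(C)C
F10 | step 16 | C8 chloromethanesulfonate of 24 | CN(C)CC1C(=O)O[C@H]2[C@H]1[C@@H](OS(=O)(=O)CCl)C[C@@]1(C)C=CC(=O)C(CN(C)C)[C@@H]2O1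
F11 | step 16 | caesium angelate | C/C=C(/C)C(=O)[O-].[Cs+]
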